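**Plan**

1. First cut: the two C–C bonds of the bridging CH2 (chromene C6–CH2 and CH2–C6 of the filicinic acid ring). This gives chromene diol 12, the one-carbon iminium salt 13 and acetylfilicinic acid 16.
2. Second cut: the aryl ether bond O1–C8a of the pyran ring (intramolecular SNAr of a tertiary alkoxide on an aryl fluoride). Then C4a–C4 (Sonogashira, Z-semihydrogenation) and C8–acetyl (iodine–magnesium exchange, acylation), back to the C2v-symmetric 1-fluoro-2,6-diiodo-3,5-bis(methoxymethoxy)benzene 3 and 5-fluororesorcinol 1.
3. Enabling feature: in the benzene ring of the chromene, C8a is ortho to the acetyl-bearing C8 and meta to the oxygens on C5 and C7, so F–C8a=C8–C(=O)CH3 is a vinylogous acyl fluoride. Only C8a carries a leaving group, which fixes the fusion with the pyran oxygen next to the acetyl group (the regiochemical problem of chromenylating an acylphloroglucinol).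
4. Forward order: substituents placed on symmetric arene 3 → pyran ring closed (step 6) → phenols freed → C6 aminomethylated → joined through an ortho-quinone methide to the filicinic acid ring, made separately by gem-dimethylation of 2,4,6-trihydroxyacetophenone.
5. Stereochemistry: the target has no stereocentre. The only stereo-element on the way is the Z alkene of 8 (syn hydrogenation of the alkyne), which becomes the endocyclic C3=C4 bond.

Key step: step 6

Remark: the enolised β-triketone and the phloroglucinol unit are written as the tautomers of the given SMILES; tautomers are treated as one compound.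

**Route**

Step 1
Reactants: 1 5-fluororesorcinol (5-fluorobenzene-1,3-diol)
Product: 2 1-fluoro-3,5-bis(methoxymethoxy)benzene
Conditions: NaH (2.4 equiv), MOMCl (2.4 equiv), DMF, 0 °C → rt
Reagents that add atoms: chloromethyl methyl ether (MOMCl), COCCl
Why: Twofold Williamson-type O-alkylation of the sodium phenoxides with the reactive α-chloro ether should give the bis-MOM ether, which keeps both phenols as base-stable acetals through steps 3 to 6.

Step 2
Reactants: 2 1-fluoro-3,5-bis(methoxymethoxy)benzene
Product: 3 1-fluoro-2,6-diiodo-3,5-bis(methoxymethoxy)benzene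
Conditions: NIS (2.2 equiv), TFA (10 mol%), MeCN, 0 °C → rt, dark
Reagents that add atoms: N-iodosuccinimide (NIS), O=C1CCC(=O)N1I
Why: Electrophilic aromatic iodination should enter twice at the two equivalent positions that are para to one MOM ether and ortho to the other (both ortho to fluorine), the position between the two MOM ethers being the most hindered one as in the 4,6-dihalogenation of resorcinol diethers, so that a C2v-symmetric diiodide results.

Step 3
Reactants: 3 1-fluoro-2,6-diiodo-3,5-bis(methoxymethoxy)benzene
Product: 5 1-[2-fluoro-3-iodo-4,6-bis(methoxymethoxy)phenyl]ethan-1-one, via arylmagnesium chloride 4 (not isolated)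
Conditions: i-PrMgCl·LiCl (1.05 equiv), THF, −40 °C; then MeC(O)N(OMe)Me (1.5 equiv), −40 °C → rt; aq. NH4Cl
Reagents that add atoms: N-methoxy-N-methylacetamide, CC(=O)N(C)OC
Why: Iodine–magnesium exchange (Knochel exchange), accelerated by the ortho fluorine and the ortho MOM ether, should stop after one exchange because the two iodines are equivalent and the electron-rich aryl Grignard resists a second exchange, and Weinreb ketone synthesis then delivers the methyl ketone without over-addition.

Step 4
Reactants: 5 1-[2-fluoro-3-iodo-4,6-bis(methoxymethoxy)phenyl]ethan-1-one; 6 2-methylbut-3-yn-2-ol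
Product: 7 1-[2-fluoro-3-(3-hydroxy-3-methylbut-1-yn-1-yl)-4,6-bis(methoxymethoxy)phenyl]ethan-1-one
Conditions: Pd(PPh3)2Cl2 (5 mol%), CuI (10 mol%), Et3N, THF, 50 °C
Reagents that add atoms: none
Why: Sonogashira coupling should take place only at the aryl iodide (the C–F bond is inert to oxidative addition) and needs no protection of the tertiary alcohol.

Step 5
Reactants: 7 1-[2-fluoro-3-(3-hydroxy-3-methylbut-1-yn-1-yl)-4,6-bis(methoxymethoxy)phenyl]ethan-1-one
Product: 8 1-{2-fluoro-3-[(1Z)-3-hydroxy-3-methylbut-1-en-1-yl]-4,6-bis(methoxymethoxy)phenyl}ethan-1-one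
Conditions: H2 (1 atm), Pd/CaCO3 poisoned with Pb(OAc)2 (Lindlar catalyst), quinoline, EtOAc, rt
Reagents that add atoms: none
Why: Lindlar semihydrogenation adds both hydrogens to the same face of the alkyne and should give the Z alkene, the geometry that places the carbinol oxygen next to C8a.

Step 6
Reactants: 8 1-{2-fluoro-3-[(1Z)-3-hydroxy-3-methylbut-1-en-1-yl]-4,6-bis(methoxymethoxy)phenyl}ethan-1-one
Product: 11 1-[5,7-bis(methoxymethoxy)-2,2-dimethyl-2H-chromen-8-yl]ethan-1-one, via potassium alkoxide 9 (not isolated), via Meisenheimer adduct 10 (not isolated)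
Conditions: KN(SiMe3)2 (1.05 equiv), THF–DMF (5:1), −20 °C → rt
Reagents that add atoms: none
Why: KN(SiMe3)2 deprotonates the tertiary alcohol to alkoxide 9, whose oxygen adds to C8a to give Meisenheimer adduct 10, in which the charge is held as the enolate of the C8 acetyl group, and loss of fluoride then restores the benzene ring and leaves the pyran closed at its aryl ether bond (addition–elimination, SNAr). The closest known reaction type is the intramolecular displacement of a fluoride ortho to an aryl ketone by an alkoxide, the usual route from ortho-fluoroaryl ketones to chromans and related cyclic aryl ethers. The pyran ring closes in the 6-exo-trig mode (the accepting C8a=C8 π bond lies outside the new ring), and the Z alkene set in step 5 holds the oxygen over C8a and becomes the endocyclic C3=C4 bond. No stereocentre is formed. The step needs regioselectivity (pyran oxygen ortho to the acetyl group, not para), and this is secured because C8a is the only ring carbon that carries a leaving group and the two MOM ethers are meta to it and so do not oppose the anionic adduct. It also needs O-attack to compete with reversible enolisation of the methyl ketone, which one equivalent of a non-nucleophilic base and the six-membered intramolecular closure should secure.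

Step 7
Reactants: 11 1-[5,7-bis(methoxymethoxy)-2,2-dimethyl-2H-chromen-8-yl]ethan-1-one
Product: 12 1-(5,7-dihydroxy-2,2-dimethyl-2H-chromen-8-yl)ethan-1-one
Conditions: p-TsOH·H2O (20 mol%), MeOH, 45 °C
Reagents that add atoms: none
Why: Acid-catalysed acetal exchange of the two aryl MOM ethers with methanol should free both phenols (the C7 ether next to the acetyl group first) under conditions mild enough for the chromene double bond.

Step 8
Reactants: 12 1-(5,7-dihydroxy-2,2-dimethyl-2H-chromen-8-yl)ethan-1-one; 13 N,N-dimethylmethylideneammonium iodide (Eschenmoser's salt)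
Product: 14 1-{6-[(dimethylamino)methyl]-5,7-dihydroxy-2,2-dimethyl-2H-chromen-8-yl}ethan-1-one
Conditions: Et3N (1.1 equiv), CH2Cl2, 0 °C → rt
Reagents that add atoms: none
Why: Aromatic Mannich reaction with the preformed iminium salt should occur at C6, the only unsubstituted ring position and one flanked by two phenolic hydroxyls.

Step 9
Reactants: 15 2,4,6-trihydroxyacetophenone
Product: 16 2-acetyl-3,5-dihydroxy-4,4-dimethylcyclohexa-2,5-dien-1-one (acetylfilicinic acid)
Conditions: NaOMe (3 equiv), MeI (2.2 equiv), MeOH, 0 °C → rt; acidic work-up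
Reagents that add atoms: iodomethane, CI
Why: Twofold dearomatising C-methylation at one ring carbon of the phloroglucinol anion, the known route from acylphloroglucinols to acylfilicinic acids, should give the gem-dimethyl enolised trione.

Step 10
Reactants: 14 1-{6-[(dimethylamino)methyl]-5,7-dihydroxy-2,2-dimethyl-2H-chromen-8-yl}ethan-1-one; 16 acetylfilicinic acid (1.2 equiv)
Product: 18 2-acetyl-6-[(8-acetyl-5,7-dihydroxy-2,2-dimethyl-2H-chromen-6-yl)methyl]-3,5-dihydroxy-4,4-dimethylcyclohexa-2,5-dien-1-one (CNP0333383.0), via ortho-quinone methide 17 (not isolated)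
Conditions: 1,4-dioxane, 90 °C
Reagents that add atoms: none
Why: Thermal loss of dimethylamine from the ortho-hydroxybenzylamine should give ortho-quinone methide 17, which is trapped by Michael addition of the vinylogous acid 16 through its only ring C–H carbon, so that the unsymmetrical methylene-bridged dimer forms without the homodimers of a free formaldehyde condensation.

**Compound list**

1 | 5-fluororesorcinol (5-fluorobenzene-1,3-diol) | Oc1cc(O)cc(F)c1 | starting material
2 | 1-fluoro-3,5-bis(methoxymethoxy)benzene | COCOc1cc(F)cc(OCOC)c1 | intermediate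
3 | 1-fluoro-2,6-diiodo-3,5-bis(methoxymethoxy)benzene | COCOc1cc(OCOC)c(I)c(F)c1I | intermediate
4 | [2-fluoro-3-iodo-4,6-bis(methoxymethoxy)phenyl]magnesium chloride (LiCl complex, formed in the flask, not isolated) | COCOc1cc(OCOC)c(I)c(F)c1[Mg]Cl | intermediate
5 | 1-[2-fluoro-3-iodo-4,6-bis(methoxymethoxy)phenyl]ethan-1-one | CC(=O)c1c(F)c(I)c(OCOC)cc1OCOC | intermediate
6 | 2-methylbut-3-yn-2-ol | CC(C)(O)C#C | starting material
7 | 1-[2-fluoro-3-(3-hydroxy-3-methylbut-1-yn-1-yl)-4,6-bis(methoxymethoxy)phenyl]ethan-1-one | CC(=O)c1c(F)c(C#CC(C)(C)O)c(OCOC)cc1OCOC | intermediate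
8 | 1-{2-fluoro-3-[(1Z)-3-hydroxy-3-methylbut-1-en-1-yl]-4,6-bis(methoxymethoxy)phenyl}ethan-1-one | CC(=O)c1c(F)c(/C=C\C(C)(C)O)c(OCOC)cc1OCOC | intermediate
9 | potassium (3Z)-4-[3-acetyl-2-fluoro-4,6-bis(methoxymethoxy)phenyl]-2-methylbut-3-en-2-olate (formed in the flask, not isolated) | CC(=O)c1c(F)c(/C=C\C(C)(C)[O-])c(OCOC)cc1OCOC.[K+] | intermediate
10 | potassium 1-[8a-fluoro-5,7-bis(methoxymethoxy)-2,2-dimethyl-2H-chromen-8(8aH)-ylidene]ethan-1-olate, the Meisenheimer adduct (formed in the flask, not isolated) | CC([O-])=C1C(OCOC)=CC(OCOC)=C2C=CC(C)(C)OC12F.[K+] | intermediate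
11 | 1-[5,7-bis(methoxymethoxy)-2,2-dimethyl-2H-chromen-8-yl]ethan-1-one | CC(=O)c1c(OCOC)cc(OCOC)c2c1OC(C)(C)C=C2 | intermediate
12 | 1-(5,7-dihydroxy-2,2-dimethyl-2H-chromen-8-yl)ethan-1-one | CC(=O)c1c(O)cc(O)c2c1OC(C)(C)C=C2 | intermediate
13 | N,N-dimethylmethylideneammonium iodide (Eschenmoser's salt) | C[N+](C)=C.[I-] | starting material
14 | 1-{6-[(dimethylamino)methyl]-5,7-dihydroxy-2,2-dimethyl-2H-chromen-8-yl}ethan-1-one | CC(=O)c1c(O)c(CN(C)C)c(O)c2c1OC(C)(C)C=C2 | intermediate
15 | 2,4,6-trihydroxyacetophenone | CC(=O)c1c(O)cc(O)cc1O | starting material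
16 | 2-acetyl-3,5-dihydroxy-4,4-dimethylcyclohexa-2,5-dien-1-one (acetylfilicinic acid) | CC(=O)C1=C(O)C(C)(C)C(O)=CC1=O | intermediate
17 | 8-acetyl-5-hydroxy-2,2-dimethyl-6-methylidene-2H-chromen-7(6H)-one, the ortho-quinone methide (formed in the flask, not isolated) | C=C1C(=O)C(C(C)=O)=C2OC(C)(C)C=CC2=C1O | intermediate
18 | 2-acetyl-6-[(8-acetyl-5,7-dihydroxy-2,2-dimethyl-2H-chromen-6-yl)methyl]-3,5-dihydroxy-4,4-dimethylcyclohexa-2,5-dien-1-one (CNP0333383.0) | CC(=O)C1=C(O)C(C)(C)C(O)=C(Cc2c(O)c3c(c(C(C)=O)c2O)OC(C)(C)C=C3)C1=O | target

**Step count**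

Total step count: 10. Longest linear sequence: 9 steps (steps 1 to 8 and step 10); step 9 is a one-step side branch.

**Steps most likely to fail**

Step 6. What may go wrong: enolisation of the methyl ketone by the base switches off the activation of C8a while the base-sensitive Z-allylic alkoxide is consumed by E/Z erosion or intermolecular condensation, so that fluoride is not displaced. The fallback keeps the ring closure at the aryl ether bond but uses a saturated tether that tolerates excess base and heat, and brings in the double bond afterwards. It sets out from compound 7. Exhaustive hydrogenation of the alkyne (H2, Pd/C, EtOAc, rt) should give 1-[2-fluoro-3-(3-hydroxy-3-methylbutyl)-4,6-bis(methoxymethoxy)phenyl]ethan-1-one F1. KOt-Bu (2.2 equiv) in THF at 60 °C should then close the chroman by SNAr to 1-[5,7-bis(methoxymethoxy)-2,2-dimethyl-3,4-dihydro-2H-chromen-8-yl]ethan-1-one F2. DDQ in 1,4-dioxane at reflux should remove hydride from C4, which is stabilised by the three ring oxygens, and dehydrogenate C3–C4. The fallback comes back to the route at compound 11.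

Step 10. What may go wrong: the ortho-quinone methide is captured by the released dimethylamine or by the C3=C4 bond of a second chromene unit faster than by the filicinic acid carbon, or the aminomethyl group is transferred between partners and symmetric dimers form. The fallback reverses the roles of the two halves, so that the electrophile is generated on the filicinic acid ring. It sets out from compound 16 and uses compound 12 directly, which leaves out step 8. Mannich reaction of 16 with salt 13 (Et3N, CH2Cl2, rt) should give 2-acetyl-6-[(dimethylamino)methyl]-3,5-dihydroxy-4,4-dimethylcyclohexa-2,5-dien-1-one F3. Heating F3 with 12 in 1,4-dioxane at 90 °C should release 2-acetyl-3-hydroxy-4,4-dimethyl-6-methylidenecyclohex-2-ene-1,5-dione F4 (not isolated), which the chromene should capture at C6, its only free ring position. The fallback comes back at compound 18.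

Step 3. What may go wrong: a second iodine–magnesium exchange, loss of magnesium halide from the ortho-fluoro aryl Grignard to an aryne on warming, or enolisation of the acyl donor that merely protonates the Grignard reagent. The fallback avoids any aryl-metal reagent and installs the two carbon substituents by cross-coupling in the reverse order. It sets out from compound 3. Mono-Sonogashira coupling of the symmetric diiodide (used in excess) with 6 (Pd(PPh3)2Cl2, CuI, Et3N, THF, rt) should give 4-[2-fluoro-3-iodo-4,6-bis(methoxymethoxy)phenyl]-2-methylbut-3-yn-2-ol F5. Stille coupling of the remaining iodide with tributyl(1-ethoxyvinyl)stannane (Pd(PPh3)4, toluene, 100 °C) should give 4-[3-(1-ethoxyethenyl)-2-fluoro-4,6-bis(methoxymethoxy)phenyl]-2-methylbut-3-yn-2-ol F6. Brief hydrolysis of the enol ether (1 M HCl, THF, 0 °C) should unmask the methyl ketone. The fallback comes back at compound 7.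

**Further compounds**

F1 | step 6 | 1-[2-fluoro-3-(3-hydroxy-3-methylbutyl)-4,6-bis(methoxymethoxy)phenyl]ethan-1-one | CC(=O)c1c(F)c(CCC(C)(C)O)c(OCOC)cc1OCOC
F2 | step 6 | 1-[5,7-bis(methoxymethoxy)-2,2-dimethyl-3,4-dihydro-2H-chromen-8-yl]ethan-1-one | CC(=O)c1c(OCOC)cc(OCOC)c2c1OC(C)(C)CC2
F3 | step 10 | 2-acetyl-6-[(dimethylamino)methyl]-3,5-dihydroxy-4,4-dimethylcyclohexa-2,5-dien-1-one | CC(=O)C1=C(O)C(C)(C)C(O)=C(CN(C)C)C1=O
F4 | step 10 | 2-acetyl-3-hydroxy-4,4-dimethyl-6-methylidenecyclohex-2-ene-1,5-dione | CC(=O)C1=C(O)C(C)(C)C(=O)C(=C)C1=O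
F5 | step 3 | 4-[2-fluoro-3-iodo-4,6-bis(methoxymethoxy)phenyl]-2-methylbut-3-yn-2-ol | COCOc1cc(OCOC)c(I)c(F)c1C#CC(C)(C)O
F6 | step 3 | 4-[3-(1-ethoxyethenyl)-2-fluoro-4,6-bis(methoxymethoxy)phenyl]-2-methylbut-3-yn-2-ol | CCOC(=C)c1c(F)c(C#CC(C)(C)O)c(OCOC)cc1OCOC
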